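The acyl chain is cut from the 2-pyridone ring at C3–C1' (aryllithium plus aldehyde) and at C5'–C6' (Negishi coupling with the butenyl bromide). What remains is C1'–C5', whose methyl-bearing carbons C2' (S) and C4' (R) are syn, so the segment hides a mirror plane through C3' and maps onto meso-2,4-dimethylpentane-1,5-diol. A lipase-mediated acetyl transfer from vinyl acetate to one of the two enantiotopic hydroxymethyl groups of this achiral diol, itself one reduction away from cis-2,4-dimethylglutaric anhydride, fixes both stereocentres at once and marks which terminus becomes C1' and which C5'.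

Key step: step 2

Assumption: the Pseudomonas fluorescens lipase is taken to acetylate the hydroxymethyl group on the (S)-configured carbon of diol 2; carbinol 18 is carried on as a mixture of C1' epimers because that centre is removed in step 12.

Step 1
Reactants: 1 cis-2,4-dimethylglutaric anhydride
Product: 2 meso-2,4-dimethylpentane-1,5-diol
Conditions: LiAlH4, THF, 0 °C → reflux; then H2O, aq. NaOH
Reagents that add atoms: none
Why: Hydride reduction of a cyclic anhydride by LiAlH4 takes both acyl carbons to the primary alcohol level without touching the two α-methyl centres, so the cis (meso) relationship of 1 is carried into the diol.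

Step 2
Reactants: 2 meso-2,4-dimethylpentane-1,5-diol; 3 vinyl acetate
Product: 4 (2S,4R)-5-hydroxy-2,4-dimethylpentyl acetate
Conditions: Pseudomonas fluorescens lipase, vinyl acetate (3, excess), THF, rt; enzyme filtered off once 2 is consumed
Reagents that add atoms: none
Why: The active-site serine of the lipase is acetylated by 3 and the acyl-enzyme hands the acetyl group to the hydroxymethyl arm of 2 that sits on the (S)-configured carbon, the arm the chiral pocket places next to the acyl group; the enol released tautomerises to acetaldehyde, so the transfer cannot run backwards. The closest known reaction type is the lipase-catalysed irreversible transesterification of meso and prochiral diols with enol esters. No ring is closed and no skeletal bond is formed. No stereogenic carbon is created by bond formation; instead C2 (S) and C4 (R) of 4, mirror-related in 2, both become defined through the enzyme's choice between the two enantiotopic CH2OH groups, so the enzyme pocket is the controlling element for both. The step needs enantiotopic-group selectivity and a stop at the monoacetate: the syn-dimethyl meso array offers the pocket two mirror-image arms to tell apart, and the slower second acetylation should consume the minor monoacetate preferentially, raising the enantiomeric purity of 4 at the cost of a little diacetate.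

Step 3
Reactants: 4 (2S,4R)-5-hydroxy-2,4-dimethylpentyl acetate
Product: 5 (2S,4R)-5-iodo-2,4-dimethylpentyl acetate
Conditions: I2, PPh3, imidazole, CH2Cl2, 0 °C → rt
Reagents that add atoms: iodine, II
Why: Appel-type iodination converts the primary alcohol through its alkoxyphosphonium salt into the iodide by SN2 displacement at CH2, which leaves the neighbouring methyl-bearing stereocentre and the acetate untouched.

Step 4
Reactants: 5 (2S,4R)-5-iodo-2,4-dimethylpentyl acetate; 6 (E)-2-bromobut-2-ene
Product: 8 (2S,4R,6E)-2,4,6-trimethyloct-6-en-1-yl acetate, via alkylzinc iodide 7 (not isolated)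
Conditions: Zn dust (activated with BrCH2CH2Br, Me3SiCl), LiCl, THF, 40 °C; then 6, Pd(PPh3)4 (5 mol%), THF, 50 °C
Reagents that add atoms: none
Why: Oxidative insertion of zinc into the primary C–I bond gives an ester-tolerant alkylzinc iodide that undergoes Negishi coupling with 6, and since oxidative addition of the alkenyl bromide to zerovalent palladium and reductive elimination both proceed with retention, the C6=C7 double bond should be E (chain trans to the C8 methyl) while neither methyl-bearing centre takes part.

Step 5
Reactants: 8 (2S,4R,6E)-2,4,6-trimethyloct-6-en-1-yl acetate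
Product: 9 (2S,4R,6E)-2,4,6-trimethyloct-6-en-1-ol
Conditions: K2CO3 (0.2 equiv), MeOH, rt
Reagents that add atoms: none
Why: Base-catalysed transesterification (methanolysis of the acetate) frees the primary alcohol under conditions that touch neither the alkene nor the stereocentres.

Step 6
Reactants: 9 (2S,4R,6E)-2,4,6-trimethyloct-6-en-1-ol
Product: 10 (2S,4R,6E)-2,4,6-trimethyloct-6-enal
Conditions: 2,2,6,6-tetramethylpiperidin-1-oxyl (TEMPO, 10 mol%), PhI(OAc)2, CH2Cl2, rt; used at once
Reagents that add atoms: none
Why: Oxoammonium-mediated (TEMPO/PhI(OAc)2) oxidation stops at the aldehyde and, being free of base, should leave the α-stereocentre at C2 and the trisubstituted alkene intact.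

Step 7
Reactants: 11 4-hydroxypyridin-2(1H)-one
Product: 12 2,4-bis(methoxymethoxy)pyridine
Conditions: MOMCl, Ag2CO3, toluene, rt, dark
Reagents that add atoms: chloromethyl methyl ether (MOMCl), COCCl
Why: Silver-assisted O-alkylation of the ambident pyridone, in which the silver salt in a non-polar solvent meets the hard, oxocarbenium-like chloromethyl ether at oxygen and not at nitrogen, should convert both oxygens into MOM acetals and give a 2,4-dialkoxypyridine.

Step 8
Reactants: 12 2,4-bis(methoxymethoxy)pyridine
Product: 13 5-bromo-2,4-bis(methoxymethoxy)pyridine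
Conditions: NBS, MeCN, 0 °C → rt
Reagents that add atoms: N-bromosuccinimide, O=C1CCC(=O)N1Br
Why: Electrophilic aromatic bromination should go to C5, which is para to the C2 oxygen, ortho to the C4 oxygen and unhindered, and not to C3, which is flanked by both OMOM groups (the preference 1,3-dialkoxybenzenes show for C4), whereas the unprotected pyridone would have halogenated at C3.

Step 9
Reactants: 13 5-bromo-2,4-bis(methoxymethoxy)pyridine; 14 4-hydroxyphenylboronic acid
Product: 15 4-[4,6-bis(methoxymethoxy)pyridin-3-yl]phenol
Conditions: Pd(PPh3)4 (5 mol%), K2CO3, dioxane/H2O, 85 °C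
Reagents that add atoms: none
Why: Suzuki–Miyaura coupling of the heteroaryl bromide with the arylboronic acid forms the C5–aryl bond, the free phenol being tolerated as its phenoxide and the MOM acetals being stable to aqueous carbonate.

Step 10
Reactants: 15 4-[4,6-bis(methoxymethoxy)pyridin-3-yl]phenol
Product: 16 2,4-bis(methoxymethoxy)-5-[4-(methoxymethoxy)phenyl]pyridine
Conditions: NaH, THF, 0 °C; then MOMCl, 0 °C → rt
Reagents that add atoms: chloromethyl methyl ether (MOMCl), COCCl
Why: Williamson etherification of the sodium phenoxide caps the last acidic hydrogen, so that all three oxygens carry the same acid-labile group and the metalation in step 11 meets no proton source.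

Step 11
Reactants: 16 2,4-bis(methoxymethoxy)-5-[4-(methoxymethoxy)phenyl]pyridine; 10 (2S,4R,6E)-2,4,6-trimethyloct-6-enal
Product: 18 (2S,4R,6E)-1-{2,4-bis(methoxymethoxy)-5-[4-(methoxymethoxy)phenyl]pyridin-3-yl}-2,4,6-trimethyloct-6-en-1-ol (both C1 epimers), via 3-lithiopyridine 17 (not isolated)
Conditions: n-BuLi, THF, −78 °C; then 10, −78 → −40 °C; H2O
Reagents that add atoms: none
Why: Directed ortho-metalation should take place at C3–H, which lies between two coordinating OMOM groups on an electron-poor ring and is therefore more acidic and better chelated than the positions ortho to the single aryl OMOM group, and the aryllithium then undergoes 1,2-addition to the aldehyde, forming the carbinol centre without control, which does not matter because step 12 removes it.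

Step 12
Reactants: 18 (2S,4R,6E)-1-{2,4-bis(methoxymethoxy)-5-[4-(methoxymethoxy)phenyl]pyridin-3-yl}-2,4,6-trimethyloct-6-en-1-ol
Product: 19 (2S,4R,6E)-1-{2,4-bis(methoxymethoxy)-5-[4-(methoxymethoxy)phenyl]pyridin-3-yl}-2,4,6-trimethyloct-6-en-1-one
Conditions: Dess–Martin periodinane, pyridine, CH2Cl2, 0 °C → rt
Reagents that add atoms: none
Why: Dess–Martin oxidation converts the hindered secondary pyridyl carbinol into the ketone under buffered, near-neutral conditions and merges both C1 epimers, while the two ortho OMOM groups twist the ketone out of the ring plane and so disfavour enolisation towards the C2 stereocentre.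

Step 13
Reactants: 19 (2S,4R,6E)-1-{2,4-bis(methoxymethoxy)-5-[4-(methoxymethoxy)phenyl]pyridin-3-yl}-2,4,6-trimethyloct-6-en-1-one
Product: 20 4-hydroxy-5-(4-hydroxyphenyl)-3-[(2S,4R,6E)-2,4,6-trimethyloct-6-enoyl]pyridin-2(1H)-one
Conditions: HCl (ca. 2 M in MeOH), rt → 40 °C
Reagents that add atoms: none
Why: Acid-catalysed acetal cleavage (methanolysis of the three MOM ethers, with methanol trapping the methoxymethyl cation) unveils the phenol, the 4-hydroxyl and the 2-hydroxypyridine, which tautomerises to the 2-pyridone, and the hydrogen-bonded 3-acyl-4-hydroxypyridone should resist enolisation at C2' while dilute acid leaves the trisubstituted alkene in place.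

Compound list
1 | cis-2,4-dimethylglutaric anhydride, (3R,5S)-3,5-dimethyloxane-2,6-dione (meso) | C[C@H]1C[C@@H](C)C(=O)OC1=O | starting material
2 | meso-2,4-dimethylpentane-1,5-diol, (2R,4S) | OC[C@H](C)C[C@H](C)CO | intermediate
3 | vinyl acetate | CC(=O)OC=C | starting material
4 | (2S,4R)-5-hydroxy-2,4-dimethylpentyl acetate | OC[C@H](C)C[C@H](C)COC(C)=O | intermediate
5 | (2S,4R)-5-iodo-2,4-dimethylpentyl acetate | IC[C@H](C)C[C@H](C)COC(C)=O | intermediate
6 | (E)-2-bromobut-2-ene | C/C=C(\C)Br | starting material
7 | [(2R,4S)-5-acetoxy-2,4-dimethylpentyl]zinc iodide (formed in the flask) | I[Zn]C[C@H](C)C[C@H](C)COC(C)=O | intermediate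
8 | (2S,4R,6E)-2,4,6-trimethyloct-6-en-1-yl acetate | C/C=C(\C)C[C@H](C)C[C@H](C)COC(C)=O | intermediate
9 | (2S,4R,6E)-2,4,6-trimethyloct-6-en-1-ol | C/C=C(\C)C[C@H](C)C[C@H](C)CO | intermediate
10 | (2S,4R,6E)-2,4,6-trimethyloct-6-enal | C/C=C(\C)C[C@H](C)C[C@H](C)C=O | intermediate
11 | 4-hydroxypyridin-2(1H)-one | O=c1cc(O)cc[nH]1 | starting material
12 | 2,4-bis(methoxymethoxy)pyridine | COCOc1ccnc(OCOC)c1 | intermediate
13 | 5-bromo-2,4-bis(methoxymethoxy)pyridine | COCOc1cc(OCOC)c(Br)cn1 | intermediate
14 | 4-hydroxyphenylboronic acid | OB(O)c1ccc(O)cc1 | starting material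
15 | 4-[4,6-bis(methoxymethoxy)pyridin-3-yl]phenol | COCOc1cc(OCOC)c(-c2ccc(O)cc2)cn1 | intermediate
16 | 2,4-bis(methoxymethoxy)-5-[4-(methoxymethoxy)phenyl]pyridine | COCOc1cc(OCOC)c(-c2ccc(OCOC)cc2)cn1 | intermediate
17 | {2,4-bis(methoxymethoxy)-5-[4-(methoxymethoxy)phenyl]pyridin-3-yl}lithium (formed in the flask) | [Li]c1c(OCOC)ncc(-c2ccc(OCOC)cc2)c1OCOC | intermediate
18 | (2S,4R,6E)-1-{2,4-bis(methoxymethoxy)-5-[4-(methoxymethoxy)phenyl]pyridin-3-yl}-2,4,6-trimethyloct-6-en-1-ol (both C1 epimers) | C/C=C(\C)C[C@H](C)C[C@H](C)C(O)c1c(OCOC)ncc(-c2ccc(OCOC)cc2)c1OCOC | intermediate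
19 | (2S,4R,6E)-1-{2,4-bis(methoxymethoxy)-5-[4-(methoxymethoxy)phenyl]pyridin-3-yl}-2,4,6-trimethyloct-6-en-1-one | C/C=C(\C)C[C@H](C)C[C@H](C)C(=O)c1c(OCOC)ncc(-c2ccc(OCOC)cc2)c1OCOC | intermediate
20 | 4-hydroxy-5-(4-hydroxyphenyl)-3-[(2S,4R,6E)-2,4,6-trimethyloct-6-enoyl]pyridin-2(1H)-one | C/C=C(\C)C[C@H](C)C[C@H](C)C(=O)c1c(O)c(-c2ccc(O)cc2)c[nH]c1=O | target

Total step count: 13. Longest linear sequence: 9 steps (steps 1–6, then 11–13); steps 7–10 build the pyridine partner in parallel.

Steps most likely to fail

Step 2. The acyl transfer may not tell the two enantiotopic arms apart cleanly enough, or may run on to the diacetate and erode the material balance. The fallback uses the hydrolytic direction and exchanges the roles of the two termini. It sets out from 2: Ac2O and pyridine would give meso-2,4-dimethylpentane-1,5-diyl diacetate F1. Lipase-mediated hydrolysis of one enantiotopic ester in pH 7 phosphate buffer (porcine pancreatic lipase, or the Pseudomonas lipase, which should now unmask the arm it would otherwise have acylated) would give the mirror-image monoacetate, (2R,4S)-5-hydroxy-2,4-dimethylpentyl acetate F2. Its free hydroxyl sits on the arm destined to be C1', so it would be capped (TBSCl, imidazole, DMF) as (2R,4S)-5-[(tert-butyldimethylsilyl)oxy]-2,4-dimethylpentyl acetate F3. Removal of the acetate (K2CO3, MeOH) would give (2R,4S)-5-[(tert-butyldimethylsilyl)oxy]-2,4-dimethylpentan-1-ol F4. The freed end would then pass through the same iodination (I2, PPh3, imidazole) to tert-butyl{[(2S,4R)-5-iodo-2,4-dimethylpentyl]oxy}dimethylsilane F5, zinc insertion to {(2R,4S)-5-[(tert-butyldimethylsilyl)oxy]-2,4-dimethylpentyl}zinc iodide F6, and coupling with 6 under Pd(PPh3)4 to tert-butyldimethyl{[(2S,4R,6E)-2,4,6-trimethyloct-6-en-1-yl]oxy}silane F7. Bu4NF in THF would then bring the route back at 9. Either monoacetate enantiomer of high purity is therefore usable.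

Step 4. Zinc insertion into the β-branched iodide may stall, or the alkylzinc may be lost through protonation or through β-hydride elimination at palladium. The fallback inverts the polarity of the coupling. It sets out from 6 and 5: bromine–lithium exchange on 6 (t-BuLi, 2 equiv, Et2O, −78 °C), with retention of geometry, would give (Z)-but-2-en-2-yllithium F8 (the descriptor changes because lithium ranks below carbon; the two methyl groups stay cis). ZnCl2 would convert it into (E)-but-2-en-2-ylzinc chloride F9. This would be coupled with iodide 5 as the electrophile under a palladium/trialkylphosphine system suited to unactivated primary alkyl halides (Pd2(dba)3, tricyclopentylphosphine, N-methylimidazole, THF/NMP, 80 °C), coming back to the route at 8.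

Step 11. Butyllithium may metalate at a wrong site (ortho to the aryl OMOM group) or add to the pyridine ring instead of removing the C3 proton. The fallback changes the order of events at the heterocycle, so that an amide base acts on a substrate with only one acidified position and the aryl group arrives later. It sets out from 13 and 10: LiN(iPr)2 in THF at −78 °C would remove the C3 proton between the two OMOM groups without touching the bromide, giving [5-bromo-2,4-bis(methoxymethoxy)pyridin-3-yl]lithium F10. Addition to 10 would give (2S,4R,6E)-1-[5-bromo-2,4-bis(methoxymethoxy)pyridin-3-yl]-2,4,6-trimethyloct-6-en-1-ol F11. Suzuki–Miyaura coupling with 14 (Pd(PPh3)4, K2CO3, dioxane/H2O) would be run at this carbinol stage, where no ketone makes the C2 centre base-labile, and would give 4-{5-[(2S,4R,6E)-1-hydroxy-2,4,6-trimethyloct-6-en-1-yl]-4,6-bis(methoxymethoxy)pyridin-3-yl}phenol F12. Phenol-selective alkylation (MOMCl, K2CO3, acetone) would bring the route back at 18.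

Further compounds
F1 | step 2 | meso-2,4-dimethylpentane-1,5-diyl diacetate | CC(=O)OC[C@H](C)C[C@H](C)COC(C)=O
F2 | step 2 | (2R,4S)-5-hydroxy-2,4-dimethylpentyl acetate | OC[C@@H](C)C[C@@H](C)COC(C)=O
F3 | step 2 | (2R,4S)-5-[(tert-butyldimethylsilyl)oxy]-2,4-dimethylpentyl acetate | CC(C)(C)[Si](C)(C)OC[C@@H](C)C[C@@H](C)COC(C)=O
F4 | step 2 | (2R,4S)-5-[(tert-butyldimethylsilyl)oxy]-2,4-dimethylpentan-1-ol | CC(C)(C)[Si](C)(C)OC[C@@H](C)C[C@@H](C)CO
F5 | step 2 | tert-butyl{[(2S,4R)-5-iodo-2,4-dimethylpentyl]oxy}dimethylsilane | CC(C)(C)[Si](C)(C)OC[C@@H](C)C[C@@H](C)CI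
F6 | step 2 | {(2R,4S)-5-[(tert-butyldimethylsilyl)oxy]-2,4-dimethylpentyl}zinc iodide | CC(C)(C)[Si](C)(C)OC[C@@H](C)C[C@@H](C)C[Zn]I
F7 | step 2 | tert-butyldimethyl{[(2S,4R,6E)-2,4,6-trimethyloct-6-en-1-yl]oxy}silane | C/C=C(\C)C[C@H](C)C[C@H](C)CO[Si](C)(C)C(C)(C)C
F8 | step 4 | (Z)-but-2-en-2-yllithium | C/C=C(\C)[Li]
F9 | step 4 | (E)-but-2-en-2-ylzinc chloride | C/C=C(\C)[Zn]Cl
F10 | step 11 | [5-bromo-2,4-bis(methoxymethoxy)pyridin-3-yl]lithium | [Li]c1c(OCOC)ncc(Br)c1OCOC
F11 | step 11 | (2S,4R,6E)-1-[5-bromo-2,4-bis(methoxymethoxy)pyridin-3-yl]-2,4,6-trimethyloct-6-en-1-ol (both C1 epimers) | C/C=C(\C)C[C@H](C)C[C@H](C)C(O)c1c(OCOC)ncc(Br)c1OCOC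
F12 | step 11 | 4-{5-[(2S,4R,6E)-1-hydroxy-2,4,6-trimethyloct-6-en-1-yl]-4,6-bis(methoxymethoxy)pyridin-3-yl}phenol (both carbinol epimers) | C/C=C(\C)C[C@H](C)C[C@H](C)C(O)c1c(OCOC)ncc(-c2ccc(O)cc2)c1OCOC
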